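**Assumption:** the target has no stereocentre (it is achiral), so "single enantiomer" is met by the constitution alone. The only stereo-elements in the route are the alkene geometries of 5–7, which are erased in step 5.

## Retrosynthetic overview

1. Target 19 ⇐ 18 ⇐ 17 by aryl ester hydrolysis, then threefold O-debenzylation (ring A keeps its OMe).
2. 17 ⇐ dibromide 12 + 2 × benzylzinc 14 (twofold Negishi coupling); 12 ⇐ bibenzyl 9 by dibromination ortho to the side chain, with ring B switched off as its pivalate.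
3. Bibenzyl 8 ⇐ cis-stilbene 7 ⇐ α-arylcinnamic acid 6 (decarboxylation, C=C reduction).
4. Key C–C bond (the future CH2–CH2 bridge): Perkin aldol-type condensation of aldehyde 3 (from 3,5-dimethoxybenzaldehyde 1) with 3-hydroxyphenylacetic acid 4.
5. No ring is built. Ring A (from 1) and ring B (from 4) are joined first; the two p-oxybenzyl rings (from 13) are attached last.

## Route

Step 1
Reactants: 1 3,5-dimethoxybenzaldehyde
Product: 2 3-hydroxy-5-methoxybenzaldehyde
Conditions: NaSEt (2.5 equiv), DMF, 150 °C, 1–2 h; then 1 M HCl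
Reagents that add atoms: none
Why: Thiolate SN2 O-demethylation stops cleanly after one methyl group because the phenoxide formed makes the second aryloxide a far poorer leaving group; no stereocentre is involved.

Step 2
Reactants: 2 3-hydroxy-5-methoxybenzaldehyde
Product: 3 3-(benzyloxy)-5-methoxybenzaldehyde
Conditions: BnBr (1.1 equiv), K2CO3, DMF, rt
Reagents that add atoms: benzyl bromide, BrCc1ccccc1
Why: Williamson ether synthesis on the only phenol gives the ring A aldehyde with differentiated oxygens (OBn to be freed at the end, OMe to stay).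

Step 3
Reactants: 3 3-(benzyloxy)-5-methoxybenzaldehyde; 4 3-hydroxyphenylacetic acid
Product: 6 (2E)-3-[3-(benzyloxy)-5-methoxyphenyl]-2-(3-hydroxyphenyl)prop-2-enoic acid, via O-acetylated acrylic acid 5 (not isolated)
Conditions: Ac2O, Et3N, 120 °C, 8 h; then 2 M NaOH, THF/H2O, rt; then HCl to pH 2
Reagents that add atoms: none
Why: Perkin condensation, an intermolecular aldol-type addition of the mixed-anhydride enolate of 4 to aldehyde 3 followed by β-elimination, gives the thermodynamic (E)-2,3-diarylacrylic acid (aryl groups cis); the aryl acetate formed in the flask is cleaved in the basic work-up, and no stereocentre is created.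

Step 4
Reactants: 6 (2E)-3-[3-(benzyloxy)-5-methoxyphenyl]-2-(3-hydroxyphenyl)prop-2-enoic acid
Product: 7 3-{(Z)-2-[3-(benzyloxy)-5-methoxyphenyl]ethenyl}phenol
Conditions: Cu powder, quinoline, 220 °C, 2 h, N2
Reagents that add atoms: none
Why: Copper–quinoline protodecarboxylation of an α-arylcinnamic acid replaces CO2H by H with retention, giving the cis-stilbene, whose geometry is irrelevant because the alkene is saturated next.

Step 5
Reactants: 7 3-{(Z)-2-[3-(benzyloxy)-5-methoxyphenyl]ethenyl}phenol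
Product: 8 3-{2-[3-(benzyloxy)-5-methoxyphenyl]ethyl}phenol
Conditions: TsNHNH2 (6 equiv, portionwise), NaOAc (aq), DME, reflux
Reagents that add atoms: none
Why: Diimide transfer hydrogenation saturates the stilbene C=C by concerted syn delivery of two hydrogens and leaves the benzyl ether untouched, which Pd/C–H2 would not; no stereocentre results.

Step 6
Reactants: 8 3-{2-[3-(benzyloxy)-5-methoxyphenyl]ethyl}phenol
Product: 9 3-{2-[3-(benzyloxy)-5-methoxyphenyl]ethyl}phenyl pivalate
Conditions: PivCl (1.2 equiv), Et3N, DMAP (cat.), CH2Cl2, 0 °C → rt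
Reagents that add atoms: pivaloyl chloride, CC(C)(C)C(=O)Cl
Why: DMAP-catalysed O-acylation of the single phenol turns ring B from an anisole-like arene into a deactivated aryl ester, so that only ring A is halogenated in the next step.

Step 7
Reactants: 9 3-{2-[3-(benzyloxy)-5-methoxyphenyl]ethyl}phenyl pivalate
Product: 12 3-{2-[3-(benzyloxy)-2,6-dibromo-5-methoxyphenyl]ethyl}phenyl pivalate, via 2-bromo monobromide 10 (not isolated), via 6-bromo monobromide 11 (not isolated)
Conditions: NBS (2.05 equiv), MeCN, 0 °C → rt, dark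
Reagents that add atoms: N-bromosuccinimide, O=C1CCC(=O)N1Br
Why: Electrophilic aromatic bromination of the resorcinol diether goes to the two positions that are para to one alkoxy group and ortho to the other (C2 and C6, as with orcinol dimethyl ether); the position between the two oxygens and the acyloxy-substituted ring B react far more slowly.

Step 8
Reactants: 13 4-(benzyloxy)benzyl chloride
Product: 14 [4-(benzyloxy)benzyl]zinc chloride (about 0.5 M in THF, titrated, used directly)
Conditions: Zn dust (activated with BrCH2CH2Br/TMSCl), LiCl, THF, 25 °C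
Reagents that add atoms: zinc, [Zn]
Why: LiCl-promoted oxidative insertion of zinc into the benzylic C–Cl bond gives the benzylzinc reagent with little Wurtz homocoupling.

Step 9
Reactants: 12 3-{2-[3-(benzyloxy)-2,6-dibromo-5-methoxyphenyl]ethyl}phenyl pivalate; 14 [4-(benzyloxy)benzyl]zinc chloride (3 equiv)
Product: 17 3-(2-{3-(benzyloxy)-2,6-bis[4-(benzyloxy)benzyl]-5-methoxyphenyl}ethyl)phenyl pivalate, via 2-benzylated 6-bromide 15 (not isolated), via 6-benzylated 2-bromide 16 (not isolated)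
Conditions: Pd(OAc)2 (5 mol%), SPhos (10 mol%), THF, 25 → 60 °C
Reagents that add atoms: none
Why: Twofold Negishi sp2–sp3 cross-coupling works because SPhos–Pd inserts into hindered, electron-rich aryl bromides and the benzylzinc has no β-hydrogen, while the pivalate and the benzyl ethers are inert to both Pd(0) and organozinc.

Step 10
Reactants: 17 3-(2-{3-(benzyloxy)-2,6-bis[4-(benzyloxy)benzyl]-5-methoxyphenyl}ethyl)phenyl pivalate
Product: 18 3-(2-{3-(benzyloxy)-2,6-bis[4-(benzyloxy)benzyl]-5-methoxyphenyl}ethyl)phenol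
Conditions: NaOH, THF/MeOH/H2O, 50 °C; then 1 M HCl
Reagents that add atoms: none
Why: Saponification of the aryl ester (phenoxide leaving group) frees the ring B phenol while the benzyl and methyl ethers are stable to base, and doing it before debenzylation keeps the air-sensitive polyphenol out of alkali.

Step 11
Reactants: 18 3-(2-{3-(benzyloxy)-2,6-bis[4-(benzyloxy)benzyl]-5-methoxyphenyl}ethyl)phenol
Product: 19 3-[2-(3-hydroxyphenyl)ethyl]-2,4-bis(4-hydroxybenzyl)-5-methoxyphenol (the target)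
Conditions: H2 (1 atm), 10% Pd/C, EtOAc/MeOH, rt
Reagents that add atoms: none
Why: Catalytic hydrogenolysis cleaves the three aryl benzyl ethers under neutral conditions, while the methyl ether and the diarylmethane and bibenzyl C–C bonds are inert; the product has no stereocentre.

## Compound list

1 | 3,5-dimethoxybenzaldehyde | COc1cc(C=O)cc(OC)c1 | starting material
2 | 3-hydroxy-5-methoxybenzaldehyde | COc1cc(O)cc(C=O)c1 | intermediate
3 | 3-(benzyloxy)-5-methoxybenzaldehyde | COc1cc(C=O)cc(OCc2ccccc2)c1 | intermediate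
4 | 3-hydroxyphenylacetic acid | OC(=O)Cc1cccc(O)c1 | starting material
5 | (2E)-2-(3-acetoxyphenyl)-3-[3-(benzyloxy)-5-methoxyphenyl]prop-2-enoic acid | OC(=O)/C(=C/c1cc(OC)cc(OCc2ccccc2)c1)c1cccc(OC(C)=O)c1 | intermediate (not isolated)
6 | (2E)-3-[3-(benzyloxy)-5-methoxyphenyl]-2-(3-hydroxyphenyl)prop-2-enoic acid | OC(=O)/C(=C/c1cc(OC)cc(OCc2ccccc2)c1)c1cccc(O)c1 | intermediate
7 | 3-{(Z)-2-[3-(benzyloxy)-5-methoxyphenyl]ethenyl}phenol | Oc1cccc(/C=C\c2cc(OC)cc(OCc3ccccc3)c2)c1 | intermediate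
8 | 3-{2-[3-(benzyloxy)-5-methoxyphenyl]ethyl}phenol | Oc1cccc(CCc2cc(OC)cc(OCc3ccccc3)c2)c1 | intermediate
9 | 3-{2-[3-(benzyloxy)-5-methoxyphenyl]ethyl}phenyl pivalate | CC(C)(C)C(=O)Oc1cccc(CCc2cc(OC)cc(OCc3ccccc3)c2)c1 | intermediate
10 | 3-{2-[3-(benzyloxy)-2-bromo-5-methoxyphenyl]ethyl}phenyl pivalate (Br between side chain and OBn) | CC(C)(C)C(=O)Oc1cccc(CCc2c(Br)c(OCc3ccccc3)cc(OC)c2)c1 | intermediate (not isolated)
11 | 3-{2-[5-(benzyloxy)-2-bromo-3-methoxyphenyl]ethyl}phenyl pivalate (Br between side chain and OMe) | CC(C)(C)C(=O)Oc1cccc(CCc2cc(OCc3ccccc3)cc(OC)c2Br)c1 | intermediate (not isolated)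
12 | 3-{2-[3-(benzyloxy)-2,6-dibromo-5-methoxyphenyl]ethyl}phenyl pivalate | CC(C)(C)C(=O)Oc1cccc(CCc2c(Br)c(OCc3ccccc3)cc(OC)c2Br)c1 | intermediate
13 | 4-(benzyloxy)benzyl chloride | ClCc1ccc(OCc2ccccc2)cc1 | starting material
14 | [4-(benzyloxy)benzyl]zinc chloride | Cl[Zn]Cc1ccc(OCc2ccccc2)cc1 | intermediate
15 | 3-(2-{3-(benzyloxy)-2-[4-(benzyloxy)benzyl]-6-bromo-5-methoxyphenyl}ethyl)phenyl pivalate | CC(C)(C)C(=O)Oc1cccc(CCc2c(Cc3ccc(OCc4ccccc4)cc3)c(OCc3ccccc3)cc(OC)c2Br)c1 | intermediate (not isolated)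
16 | 3-(2-{3-(benzyloxy)-6-[4-(benzyloxy)benzyl]-2-bromo-5-methoxyphenyl}ethyl)phenyl pivalate | CC(C)(C)C(=O)Oc1cccc(CCc2c(Br)c(OCc3ccccc3)cc(OC)c2Cc2ccc(OCc3ccccc3)cc2)c1 | intermediate (not isolated)
17 | 3-(2-{3-(benzyloxy)-2,6-bis[4-(benzyloxy)benzyl]-5-methoxyphenyl}ethyl)phenyl pivalate | CC(C)(C)C(=O)Oc1cccc(CCc2c(Cc3ccc(OCc4ccccc4)cc3)c(OCc3ccccc3)cc(OC)c2Cc2ccc(OCc3ccccc3)cc2)c1 | intermediate
18 | 3-(2-{3-(benzyloxy)-2,6-bis[4-(benzyloxy)benzyl]-5-methoxyphenyl}ethyl)phenol | Oc1cccc(CCc2c(Cc3ccc(OCc4ccccc4)cc3)c(OCc3ccccc3)cc(OC)c2Cc2ccc(OCc3ccccc3)cc2)c1 | intermediate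
19 | 3-[2-(3-hydroxyphenyl)ethyl]-2,4-bis(4-hydroxybenzyl)-5-methoxyphenol (3,3'-dihydroxy-2,6-bis(p-hydroxybenzyl)-5-methoxybibenzyl) | COc1cc(O)c(Cc2ccc(O)cc2)c(CCc2cccc(O)c2)c1Cc1ccc(O)cc1 | target

## Step count and risks

Total step count: 11. Longest linear sequence: 10 steps (steps 1–7, then 9–11, from compound 1); step 8 is a one-step side branch.

Three steps most likely to fail:

**Step 4 (Cu/quinoline decarboxylation at 220 °C: tarring, partial loss of the benzyl ether, low yield).** The fallback sets out from aldehyde 3 and comes back to the route at bibenzyl 8. 3-Hydroxybenzyl alcohol is heated with PPh3·HBr in MeCN to give (3-hydroxybenzyl)triphenylphosphonium bromide F1. Treating F1 with KOtBu (2.2 equiv, THF, 0 °C) and then with 3 gives, by Wittig olefination, a mixture of stilbene 7 and its geometric isomer 3-{(E)-2-[3-(benzyloxy)-5-methoxyphenyl]ethenyl}phenol F2. The mixture is reduced with diimide exactly as in step 5, and both isomers converge on 8.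

**Step 7 (dibromination: risk of incomplete second bromination, attack at the carbon between the two oxygens, or over-bromination).** The fallback sets out from pivalate 9 and comes back at 17, bypassing 12 and step 9. Compound 9 is benzylated twice in a Friedel–Crafts reaction with 4-(benzyloxy)benzyl alcohol (2.2 equiv) and Bi(OTf)3 (5 mol%) in CH2Cl2/HFIP at 0 °C → rt. The p-alkoxybenzyl cation attacks the same two most nucleophilic positions of ring A, passing through 3-(2-{3-(benzyloxy)-2-[4-(benzyloxy)benzyl]-5-methoxyphenyl}ethyl)phenyl pivalate F3 and 3-(2-{5-(benzyloxy)-2-[4-(benzyloxy)benzyl]-3-methoxyphenyl}ethyl)phenyl pivalate F4, to give 17. Ring B stays deactivated by the pivalate.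

**Step 9 (twofold Negishi coupling at two di-ortho-substituted, electron-rich C–Br bonds: risk of stalling at 15/16 or protodebromination).** The fallback sets out from dibromide 12 and comes back at 17. Bromine–magnesium exchange with n-Bu3MgLi (THF, −10 °C; the pivalate is tolerated) followed by addition to 4-(benzyloxy)benzaldehyde is carried out twice in succession. The first round gives the bromo carbinols 3-(2-{3-(benzyloxy)-2-{[4-(benzyloxy)phenyl](hydroxy)methyl}-6-bromo-5-methoxyphenyl}ethyl)phenyl pivalate F5 and 3-(2-{3-(benzyloxy)-6-{[4-(benzyloxy)phenyl](hydroxy)methyl}-2-bromo-5-methoxyphenyl}ethyl)phenyl pivalate F6. The second round gives the bis-carbinol 3-(2-{3-(benzyloxy)-2,6-bis{[4-(benzyloxy)phenyl](hydroxy)methyl}-5-methoxyphenyl}ethyl)phenyl pivalate F7 as a mixture of stereoisomers at the two carbinol carbons. Ionic hydrogenation of F7 with Et3SiH/TFA (CH2Cl2, 0 °C) reduces both electron-rich diaryl carbinols to CH2, erasing those stereocentres and giving 17.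

## Further compounds

F1 | step 4 | (3-hydroxybenzyl)triphenylphosphonium bromide | [Br-].Oc1cccc(C[P+](c2ccccc2)(c2ccccc2)c2ccccc2)c1
F2 | step 4 | 3-{(E)-2-[3-(benzyloxy)-5-methoxyphenyl]ethenyl}phenol | Oc1cccc(/C=C/c2cc(OC)cc(OCc3ccccc3)c2)c1
F3 | step 7 | 3-(2-{3-(benzyloxy)-2-[4-(benzyloxy)benzyl]-5-methoxyphenyl}ethyl)phenyl pivalate | CC(C)(C)C(=O)Oc1cccc(CCc2cc(OC)cc(OCc3ccccc3)c2Cc2ccc(OCc3ccccc3)cc2)c1
F4 | step 7 | 3-(2-{5-(benzyloxy)-2-[4-(benzyloxy)benzyl]-3-methoxyphenyl}ethyl)phenyl pivalate | CC(C)(C)C(=O)Oc1cccc(CCc2cc(OCc3ccccc3)cc(OC)c2Cc2ccc(OCc3ccccc3)cc2)c1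
F5 | step 9 | 3-(2-{3-(benzyloxy)-2-{[4-(benzyloxy)phenyl](hydroxy)methyl}-6-bromo-5-methoxyphenyl}ethyl)phenyl pivalate (racemic carbinol) | CC(C)(C)C(=O)Oc1cccc(CCc2c(C(O)c3ccc(OCc4ccccc4)cc3)c(OCc3ccccc3)cc(OC)c2Br)c1
F6 | step 9 | 3-(2-{3-(benzyloxy)-6-{[4-(benzyloxy)phenyl](hydroxy)methyl}-2-bromo-5-methoxyphenyl}ethyl)phenyl pivalate (racemic carbinol) | CC(C)(C)C(=O)Oc1cccc(CCc2c(Br)c(OCc3ccccc3)cc(OC)c2C(O)c2ccc(OCc3ccccc3)cc2)c1
F7 | step 9 | 3-(2-{3-(benzyloxy)-2,6-bis{[4-(benzyloxy)phenyl](hydroxy)methyl}-5-methoxyphenyl}ethyl)phenyl pivalate (mixture of stereoisomers at the two carbinol carbons) | CC(C)(C)C(=O)Oc1cccc(CCc2c(C(O)c3ccc(OCc4ccccc4)cc3)c(OCc3ccccc3)cc(OC)c2C(O)c2ccc(OCc3ccccc3)cc2)c1
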